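**Retrosynthetic overview**

- The strategy rests on ring A of the chroman (C4a, C5, C6, C7, C8, C8a): a pentasubstituted benzene with oxygen on C5, C7 and C8a (O1), the acyl carbon on C6 para to C8a, and one hydrogen on C8.
- Target 26 comes from phenol 22 by capping the C7 phenol, unveiling and oxidising the C6 benzylic carbinol, and removing the silyl groups.
- Ring A of 22 is cut at C6–C7, C4a–C5 and C7–C8: a vinylketene from pyran-fused 3-alkoxycyclobutenone 7 (which already holds O1, C2 with its gem-dimethyl, C3 and C4) plus siloxyalkyne 17 carrying the ring B side chain.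
- 7 comes from ketene, ethoxyacetylene and prenyl bromide ([2+2], hydrolysis, cycloetherification); 17 comes from methyl 3-(4-hydroxyphenyl)propanoate by ortho-prenylation, reduction, ethynyl addition, and acetylide oxidation with O-silylation.
- Ring order: the dihydropyran ring is made first (fused to the cyclobutenone), ring B is bought, and ring A is closed last around the pyran.

Key step: step 11

Remark: ketene is used as the gas generated on demand by pyrolysis of acetone and is counted as a reagent.
Remark: the carbinol carbon of 13 to 24 is carried as the racemate, because it ends as the ketone carbon; the target has no stereocentre.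

Step 1
Reactants: 1 ethoxyacetylene; 2 prenyl bromide
Product: 4 1-ethoxy-5-methylhex-4-en-1-yne, via lithium ethoxyacetylide 3 (not isolated)
Conditions: n-BuLi, THF, −78 °C; then 2, DMPU, −78 °C to rt
Reagents that add atoms: none
Why: SN2 alkylation of a lithium alkoxyacetylide by a primary allylic bromide in a dipolar cosolvent is standard acetylide chemistry, and attack at the unhindered CH2 end of prenyl bromide should place the future C4, C3 and C2 (gem-dimethyl) carbons on the alkyne.

Step 2
Reactants: 4 1-ethoxy-5-methylhex-4-en-1-yne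
Product: 5 3-ethoxy-2-(3-methylbut-2-en-1-yl)cyclobut-2-en-1-one
Conditions: ketene (gas, excess), CH2Cl2, 0 °C
Reagents that add atoms: ketene C=C=O
Why: ketene–ynol ether [2+2] cycloaddition, in which the nucleophilic alkyl-bearing alkyne carbon bonds to the ketene carbonyl carbon so that the ethoxy group ends on C3 of the cyclobutenone, while the isolated trisubstituted alkene should be inert to ketene at this temperature.

Step 3
Reactants: 5 3-ethoxy-2-(3-methylbut-2-en-1-yl)cyclobut-2-en-1-one
Product: 6 3-hydroxy-2-(3-methylbut-2-en-1-yl)cyclobut-2-en-1-one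
Conditions: 1 M aq. HCl, THF, 0 °C to rt
Reagents that add atoms: water O
Why: acid hydrolysis of a vinylogous ester (addition of water at C3, loss of ethanol) should give the 2-prenylcyclobutane-1,3-dione, which rests as its strongly acidic enol.

Step 4
Reactants: 6 3-hydroxy-2-(3-methylbut-2-en-1-yl)cyclobut-2-en-1-one
Product: 7 3,3-dimethyl-2-oxabicyclo[4.2.0]oct-1(6)-en-7-one
Conditions: TfOH (10 mol %), CH2Cl2, 0 °C to rt; Et3N quench
Reagents that add atoms: none
Why: Brønsted acid-catalysed Markovnikov hydroalkoxylation, the cycloetherification known for 2-prenyl-1,3-diones, in which the enol oxygen captures the tertiary cation in a 6-endo closure to the 2,2-dimethyldihydropyran; the dione is symmetric, so either oxygen gives the same bicyclic vinylogous ester.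

Step 5
Reactants: 8 methyl 3-(4-hydroxyphenyl)propanoate; 2 prenyl bromide
Product: 10 methyl 3-[4-hydroxy-3-(3-methylbut-2-en-1-yl)phenyl]propanoate, via sodium phenoxide 9 (not isolated)
Conditions: NaH (1.0 equiv), toluene, 0 °C; then 2, rt
Reagents that add atoms: none
Why: ortho-C-alkylation of a sodium phenoxide in a non-polar solvent, where the tight ion pair shields oxygen and steers the allylic bromide to the ring carbon; the para position is blocked, and O-prenyl and bis-prenyl by-products would be removed by chromatography.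

Step 6
Reactants: 10 methyl 3-[4-hydroxy-3-(3-methylbut-2-en-1-yl)phenyl]propanoate
Product: 11 methyl 3-[3-(3-methylbut-2-en-1-yl)-4-(triisopropylsilyloxy)phenyl]propanoate
Conditions: TIPSCl, imidazole, DMF, rt
Reagents that add atoms: triisopropylsilyl chloride CC(C)[Si](Cl)(C(C)C)C(C)C
Why: imidazole-promoted O-silylation of a phenol; the triisopropylsilyl ether is chosen because it should survive the hydride, Grignard, alkyllithium and alkoxide conditions that follow and it blocks acid-induced chroman formation on ring B.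

Step 7
Reactants: 11 methyl 3-[3-(3-methylbut-2-en-1-yl)-4-(triisopropylsilyloxy)phenyl]propanoate
Product: 12 3-[3-(3-methylbut-2-en-1-yl)-4-(triisopropylsilyloxy)phenyl]propanal
Conditions: i-Bu2AlH (1.1 equiv), CH2Cl2, −78 °C; MeOH, then aq. potassium sodium tartrate
Reagents that add atoms: none
Why: partial reduction of a methyl ester with i-Bu2AlH at low temperature stops at the aluminium hemiacetal, which should release the aldehyde only on work-up.

Step 8
Reactants: 12 3-[3-(3-methylbut-2-en-1-yl)-4-(triisopropylsilyloxy)phenyl]propanal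
Product: 13 racemic 5-[3-(3-methylbut-2-en-1-yl)-4-(triisopropylsilyloxy)phenyl]pent-1-yn-3-ol
Conditions: HC≡CMgBr, THF, 0 °C
Reagents that add atoms: ethynylmagnesium bromide C#C[Mg]Br
Why: Grignard addition of an acetylide to an aldehyde; the new carbinol centre forms without facial control as the racemate, which is acceptable because it is oxidised to the ketone in step 14.

Step 9
Reactants: 13 racemic 5-[3-(3-methylbut-2-en-1-yl)-4-(triisopropylsilyloxy)phenyl]pent-1-yn-3-ol
Product: 14 racemic 5-[3-(3-methylbut-2-en-1-yl)-4-(triisopropylsilyloxy)phenyl]-3-(triethylsilyloxy)pent-1-yne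
Conditions: TESCl, imidazole, CH2Cl2, 0 °C to rt
Reagents that add atoms: triethylsilyl chloride CC[Si](Cl)(CC)CC
Why: standard silylation of a secondary alcohol; the triethylsilyl ether masks the hydroxyl against the ketene of step 11 and is the one silyl group that can later be removed in the presence of aryl silyl ethers.

Step 10
Reactants: 14 racemic 5-[3-(3-methylbut-2-en-1-yl)-4-(triisopropylsilyloxy)phenyl]-3-(triethylsilyloxy)pent-1-yne
Product: 17 racemic 5-[3-(3-methylbut-2-en-1-yl)-4-(triisopropylsilyloxy)phenyl]-3-(triethylsilyloxy)-1-(triisopropylsilyloxy)pent-1-yne, via lithium acetylide 15 (not isolated), via lithium ynolate 16 (not isolated)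
Conditions: n-BuLi, THF, −78 °C; t-BuOOLi (from t-BuOOH and LiN(SiMe3)2), −78 to 0 °C; TIPSOTf, −78 to 0 °C
Reagents that add atoms: tert-butyl hydroperoxide (as its lithium salt) CC(C)(C)OO; triisopropylsilyl trifluoromethanesulfonate CC(C)[Si](C(C)C)(C(C)C)OS(=O)(=O)C(F)(F)F
Why: electrophilic oxygenation of a lithium acetylide by lithium tert-butyl peroxide gives the lithium ynolate, and the hard silyl triflate should trap it on oxygen to give the triisopropylsilyl ynol ether, a known route from terminal alkynes to siloxyalkynes.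

Step 11
Reactants: 7 3,3-dimethyl-2-oxabicyclo[4.2.0]oct-1(6)-en-7-one; 17 racemic 5-[3-(3-methylbut-2-en-1-yl)-4-(triisopropylsilyloxy)phenyl]-3-(triethylsilyloxy)-1-(triisopropylsilyloxy)pent-1-yne
Product: 22 racemic 2,2-dimethyl-6-{3-[3-(3-methylbut-2-en-1-yl)-4-(triisopropylsilyloxy)phenyl]-1-(triethylsilyloxy)propyl}-5-(triisopropylsilyloxy)chroman-7-ol, via vinylketene 18 (not isolated), via spiro cyclobutenone adduct 19 (not isolated), via dienylketene 20 (not isolated), via cyclohexadienone 21 (not isolated)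
Conditions: 7 (1.3 equiv, added slowly), toluene, 80 °C, then 110 °C, argon
Reagents that add atoms: none
Why: Heating should open 7 by conrotatory 4π-electrocyclic cleavage of its C(=O)–CH2 bond to vinylketene 18, held s-cis by the pyran ring; [2+2] cycloaddition with the ynol silyl ether gives spiro cyclobutenone 19, a second 4π opening gives dienylketene 20, and disrotatory 6π-electrocyclisation (C7–C8 bond) followed by tautomerisation of dienone 21 gives phenol 22. The closest known reaction is the Danheiser benzannulation of cyclobutenones with siloxyalkynes to resorcinol monosilyl ethers, applied here to a cyclobutenone that is a ring-fused vinylogous ester. Ring A is closed as a six-membered carbocycle by the 6π-electrocyclisation onto the dihydropyran ring already in place, so the ether oxygen of 7 becomes O1 on C8a, para to C6, and the linear fusion follows from connectivity. No stereocentre is created: the spiro centre of 19 is lost on ring opening and the carbinol centre stays racemic. The step needs regioselectivity in the ketene–alkyne [2+2], which the polarisation of the ynol ether secures because its nucleophilic carbon (the one carrying the side chain) bonds to the ketene carbonyl carbon, giving C6–C7 and C4a–C5. The triisopropylsilyl group should resist the 1,3-shift to a silylketene, and slow addition of 7 keeps the vinylketene dilute against dimerisation and against acylation of the new phenol.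

Step 12
Reactants: 22 racemic 2,2-dimethyl-6-{3-[3-(3-methylbut-2-en-1-yl)-4-(triisopropylsilyloxy)phenyl]-1-(triethylsilyloxy)propyl}-5-(triisopropylsilyloxy)chroman-7-ol
Product: 23 racemic 7-(tert-butyldimethylsilyloxy)-2,2-dimethyl-6-{3-[3-(3-methylbut-2-en-1-yl)-4-(triisopropylsilyloxy)phenyl]-1-(triethylsilyloxy)propyl}-5-(triisopropylsilyloxy)chroman
Conditions: TBSOTf, 2,6-lutidine, CH2Cl2, 0 °C
Reagents that add atoms: tert-butyldimethylsilyl trifluoromethanesulfonate CC(C)(C)[Si](C)(C)OS(=O)(=O)C(F)(F)F
Why: silyl triflate silylation of a flanked phenol; capping the C7 hydroxyl removes the ortho-hydroxybenzyl arrangement, so the benzylic carbinol can be unveiled and oxidised without an ortho-quinone methide pathway.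

Step 13
Reactants: 23 racemic 7-(tert-butyldimethylsilyloxy)-2,2-dimethyl-6-{3-[3-(3-methylbut-2-en-1-yl)-4-(triisopropylsilyloxy)phenyl]-1-(triethylsilyloxy)propyl}-5-(triisopropylsilyloxy)chroman
Product: 24 racemic 1-[7-(tert-butyldimethylsilyloxy)-2,2-dimethyl-5-(triisopropylsilyloxy)chroman-6-yl]-3-[3-(3-methylbut-2-en-1-yl)-4-(triisopropylsilyloxy)phenyl]propan-1-ol
Conditions: HF·pyridine, excess pyridine, THF, 0 °C
Reagents that add atoms: none
Why: chemoselective desilylation, since under buffered acidic fluoride an alkyl triethylsilyl ether should cleave well before aryl triisopropylsilyl and hindered aryl tert-butyldimethylsilyl ethers, and the non-basic medium avoids silyl migration from the neighbouring aryl oxygens to the new alkoxide.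

Step 14
Reactants: 24 racemic 1-[7-(tert-butyldimethylsilyloxy)-2,2-dimethyl-5-(triisopropylsilyloxy)chroman-6-yl]-3-[3-(3-methylbut-2-en-1-yl)-4-(triisopropylsilyloxy)phenyl]propan-1-ol
Product: 25 1-[7-(tert-butyldimethylsilyloxy)-2,2-dimethyl-5-(triisopropylsilyloxy)chroman-6-yl]-3-[3-(3-methylbut-2-en-1-yl)-4-(triisopropylsilyloxy)phenyl]propan-1-one
Conditions: Dess–Martin periodinane, CH2Cl2, 0 °C to rt
Reagents that add atoms: none
Why: Dess–Martin oxidation of a hindered secondary benzylic alcohol to the aryl ketone, which should leave the prenyl alkene and the fully silylated electron-rich rings untouched and which removes the only stereocentre.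

Step 15
Reactants: 25 1-[7-(tert-butyldimethylsilyloxy)-2,2-dimethyl-5-(triisopropylsilyloxy)chroman-6-yl]-3-[3-(3-methylbut-2-en-1-yl)-4-(triisopropylsilyloxy)phenyl]propan-1-one
Product: 26 1-(5,7-dihydroxy-2,2-dimethylchroman-6-yl)-3-[4-hydroxy-3-(3-methylbut-2-en-1-yl)phenyl]propan-1-one (target)
Conditions: Bu4NF (3.3 equiv), AcOH, THF, 0 °C
Reagents that add atoms: none
Why: fluoride cleavage of aryl silyl ethers is fast, and the acetic acid buffer should keep the released polyphenol protonated, so the prenyl group, the chroman and the ketone are not exposed to strong base or acid.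

**Compound list**

1 | ethoxyacetylene | CCOC#C | starting material
2 | prenyl bromide (1-bromo-3-methylbut-2-ene) | CC(C)=CCBr | starting material
3 | lithium ethoxyacetylide | CCOC#C[Li] | intermediate (not isolated)
4 | 1-ethoxy-5-methylhex-4-en-1-yne | CCOC#CCC=C(C)C | intermediate
5 | 3-ethoxy-2-(3-methylbut-2-en-1-yl)cyclobut-2-en-1-one | CCOC1=C(CC=C(C)C)C(=O)C1 | intermediate
6 | 3-hydroxy-2-(3-methylbut-2-en-1-yl)cyclobut-2-en-1-one (enol of 2-prenylcyclobutane-1,3-dione) | OC1=C(CC=C(C)C)C(=O)C1 | intermediate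
7 | 3,3-dimethyl-2-oxabicyclo[4.2.0]oct-1(6)-en-7-one | O=C1CC2=C1CCC(C)(C)O2 | intermediate
8 | methyl 3-(4-hydroxyphenyl)propanoate | COC(=O)CCc1ccc(O)cc1 | starting material
9 | sodium 4-(3-methoxy-3-oxopropyl)phenoxide | COC(=O)CCc1ccc([O-])cc1.[Na+] | intermediate (not isolated)
10 | methyl 3-[4-hydroxy-3-(3-methylbut-2-en-1-yl)phenyl]propanoate | COC(=O)CCc1ccc(O)c(CC=C(C)C)c1 | intermediate
11 | methyl 3-[3-(3-methylbut-2-en-1-yl)-4-(triisopropylsilyloxy)phenyl]propanoate | COC(=O)CCc1ccc(O[Si](C(C)C)(C(C)C)C(C)C)c(CC=C(C)C)c1 | intermediate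
12 | 3-[3-(3-methylbut-2-en-1-yl)-4-(triisopropylsilyloxy)phenyl]propanal | O=CCCc1ccc(O[Si](C(C)C)(C(C)C)C(C)C)c(CC=C(C)C)c1 | intermediate
13 | racemic 5-[3-(3-methylbut-2-en-1-yl)-4-(triisopropylsilyloxy)phenyl]pent-1-yn-3-ol | C#CC(O)CCc1ccc(O[Si](C(C)C)(C(C)C)C(C)C)c(CC=C(C)C)c1 | intermediate
14 | racemic 5-[3-(3-methylbut-2-en-1-yl)-4-(triisopropylsilyloxy)phenyl]-3-(triethylsilyloxy)pent-1-yne | C#CC(O[Si](CC)(CC)CC)CCc1ccc(O[Si](C(C)C)(C(C)C)C(C)C)c(CC=C(C)C)c1 | intermediate
15 | lithium acetylide of 14 | [Li]C#CC(O[Si](CC)(CC)CC)CCc1ccc(O[Si](C(C)C)(C(C)C)C(C)C)c(CC=C(C)C)c1 | intermediate (not isolated)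
16 | lithium ynolate from 15 | [Li]OC#CC(O[Si](CC)(CC)CC)CCc1ccc(O[Si](C(C)C)(C(C)C)C(C)C)c(CC=C(C)C)c1 | intermediate (not isolated)
17 | racemic 5-[3-(3-methylbut-2-en-1-yl)-4-(triisopropylsilyloxy)phenyl]-3-(triethylsilyloxy)-1-(triisopropylsilyloxy)pent-1-yne | CC(C)[Si](C(C)C)(C(C)C)OC#CC(O[Si](CC)(CC)CC)CCc1ccc(O[Si](C(C)C)(C(C)C)C(C)C)c(CC=C(C)C)c1 | intermediate
18 | vinylketene (6,6-dimethyl-2-methylideneoxan-3-ylidene)methanone | O=C=C1CCC(C)(C)OC1=C | intermediate (not isolated)
19 | spiro cyclobutenone adduct (4-alkenylcyclobutenone spiro-fused to the 2-methylideneoxane; mixture of diastereomers) | C=C1OC(C)(C)CCC12C(=O)C(C(O[Si](CC)(CC)CC)CCc3ccc(O[Si](C(C)C)(C(C)C)C(C)C)c(CC=C(C)C)c3)=C2O[Si](C(C)C)(C(C)C)C(C)C | intermediate (not isolated)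
20 | dienylketene (isomer with the ketene carbon cis to C8a, the one that cyclises) | O=C=C(C(O[Si](CC)(CC)CC)CCc1ccc(O[Si](C(C)C)(C(C)C)C(C)C)c(CC=C(C)C)c1)/C(O[Si](C(C)C)(C(C)C)C(C)C)=C2/CCC(C)(C)OC2=C | intermediate (not isolated)
21 | cyclohexadienone (keto tautomer of 22, CH2 at C8) | O=C1CC2=C(CCC(C)(C)O2)C(O[Si](C(C)C)(C(C)C)C(C)C)=C1C(O[Si](CC)(CC)CC)CCc3ccc(O[Si](C(C)C)(C(C)C)C(C)C)c(CC=C(C)C)c3 | intermediate (not isolated)
22 | racemic 2,2-dimethyl-6-{3-[3-(3-methylbut-2-en-1-yl)-4-(triisopropylsilyloxy)phenyl]-1-(triethylsilyloxy)propyl}-5-(triisopropylsilyloxy)chroman-7-ol | CC(C)=CCc1cc(CCC(O[Si](CC)(CC)CC)c2c(O)cc3c(c2O[Si](C(C)C)(C(C)C)C(C)C)CCC(C)(C)O3)ccc1O[Si](C(C)C)(C(C)C)C(C)C | intermediate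
23 | racemic 7-(tert-butyldimethylsilyloxy) ether of 22 | CC(C)=CCc1cc(CCC(O[Si](CC)(CC)CC)c2c(O[Si](C)(C)C(C)(C)C)cc3c(c2O[Si](C(C)C)(C(C)C)C(C)C)CCC(C)(C)O3)ccc1O[Si](C(C)C)(C(C)C)C(C)C | intermediate
24 | racemic 1-[7-(tert-butyldimethylsilyloxy)-2,2-dimethyl-5-(triisopropylsilyloxy)chroman-6-yl]-3-[3-(3-methylbut-2-en-1-yl)-4-(triisopropylsilyloxy)phenyl]propan-1-ol | CC(C)=CCc1cc(CCC(O)c2c(O[Si](C)(C)C(C)(C)C)cc3c(c2O[Si](C(C)C)(C(C)C)C(C)C)CCC(C)(C)O3)ccc1O[Si](C(C)C)(C(C)C)C(C)C | intermediate
25 | 1-[7-(tert-butyldimethylsilyloxy)-2,2-dimethyl-5-(triisopropylsilyloxy)chroman-6-yl]-3-[3-(3-methylbut-2-en-1-yl)-4-(triisopropylsilyloxy)phenyl]propan-1-one | CC(C)=CCc1cc(CCC(=O)c2c(O[Si](C)(C)C(C)(C)C)cc3c(c2O[Si](C(C)C)(C(C)C)C(C)C)CCC(C)(C)O3)ccc1O[Si](C(C)C)(C(C)C)C(C)C | intermediate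
26 | 1-(5,7-dihydroxy-2,2-dimethylchroman-6-yl)-3-[4-hydroxy-3-(3-methylbut-2-en-1-yl)phenyl]propan-1-one | CC(C)=CCc1cc(CCC(=O)c2c(O)cc3c(c2O)CCC(C)(C)O3)ccc1O | target

**Step count**

Total: 15 steps. Longest linear sequence: 11 steps (steps 5 to 15); the cyclobutenone arm (steps 1 to 4) joins at step 11.

**Steps most likely to fail**

1. Step 11. The ring-fused vinylogous-ester cyclobutenone may open sluggishly, the vinylketene may dimerise, or the hindered siloxyalkyne may rearrange or decompose before it is captured. The fallback sets out from aldehyde 12 and comes back at 26. Phloroglucinol is condensed with 2-methylbut-3-en-2-ol under BF3·OEt2 in dioxane to give 2,2-dimethylchroman-5,7-diol F1. MOMCl and i-Pr2NEt give 5,7-bis(methoxymethoxy)-2,2-dimethylchroman F2. n-BuLi in THF at 0 °C should lithiate C6 between the two methoxymethyl ethers to give 6-lithio-5,7-bis(methoxymethoxy)-2,2-dimethylchroman F3, which is added to 12 at −78 °C to give the racemic bis(methoxymethyl) carbinol F4. Dess–Martin oxidation gives the bis(methoxymethyl) silyl ketone F5, Bu4NF gives the bis(methoxymethyl) phenol ketone F6, and dilute HCl in MeOH at rt removes the two methoxymethyl ethers, both ortho to the carbonyl, to give 26. The weak point of this fallback is competition between C6 and C8 in the lithiation; isomers would be separated at F4.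

2. Step 4. The product is a tertiary-alkyl vinylogous ester that can re-ionise under the acid that forms it, and the strained dione enol may suffer ring cleavage before it cyclises. The fallback sets out from 5 and comes back at 7. Mukaiyama hydration of the prenyl alkene of 5 (Co(acac)2 cat., PhSiH3, O2, THF/i-PrOH, rt) gives 3-ethoxy-2-(3-hydroxy-3-methylbutyl)cyclobut-2-en-1-one F7. Catalytic pyridinium p-toluenesulfonate in CH2Cl2 over 4 Å molecular sieves at rt should then close the pyran by intramolecular conjugate addition–elimination with loss of ethanol, under much milder acid and without a carbocation.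

3. Step 13. Desilylation may be unselective (loss or migration of an aryl silyl group), or the benzylic C–O bond may ionise before the carbinol is isolated. The fallback sets out from 22 and comes back at 26. Bu4NF with AcOH in THF at 0 °C removes all three silyl groups of 22 to give the racemic tetraol 1-(5,7-dihydroxy-2,2-dimethylchroman-6-yl)-3-[4-hydroxy-3-(3-methylbut-2-en-1-yl)phenyl]propan-1-ol F8, used at once without purification. Activated MnO2 in EtOAc at rt should then oxidise the ortho-hydroxybenzylic carbinol to 26, whose hydrogen-bonded 2,6-dihydroxyaryl ketone resists further oxidation.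

**Further compounds**

F1 | step 11 | 2,2-dimethylchroman-5,7-diol | CC1(C)CCc2c(O)cc(O)cc2O1
F2 | step 11 | 5,7-bis(methoxymethoxy)-2,2-dimethylchroman | COCOc1cc(OCOC)c2CCC(C)(C)Oc2c1
F3 | step 11 | 6-lithio-5,7-bis(methoxymethoxy)-2,2-dimethylchroman | COCOc1cc2OC(C)(C)CCc2c(OCOC)c1[Li]
F4 | step 11 | racemic 1-[5,7-bis(methoxymethoxy)-2,2-dimethylchroman-6-yl]-3-[3-(3-methylbut-2-en-1-yl)-4-(triisopropylsilyloxy)phenyl]propan-1-ol | CC(C)=CCc1cc(CCC(O)c2c(OCOC)cc3c(c2OCOC)CCC(C)(C)O3)ccc1O[Si](C(C)C)(C(C)C)C(C)C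
F5 | step 11 | 1-[5,7-bis(methoxymethoxy)-2,2-dimethylchroman-6-yl]-3-[3-(3-methylbut-2-en-1-yl)-4-(triisopropylsilyloxy)phenyl]propan-1-one | CC(C)=CCc1cc(CCC(=O)c2c(OCOC)cc3c(c2OCOC)CCC(C)(C)O3)ccc1O[Si](C(C)C)(C(C)C)C(C)C
F6 | step 11 | 1-[5,7-bis(methoxymethoxy)-2,2-dimethylchroman-6-yl]-3-[4-hydroxy-3-(3-methylbut-2-en-1-yl)phenyl]propan-1-one | CC(C)=CCc1cc(CCC(=O)c2c(OCOC)cc3c(c2OCOC)CCC(C)(C)O3)ccc1O
F7 | step 4 | 3-ethoxy-2-(3-hydroxy-3-methylbutyl)cyclobut-2-en-1-one | CCOC1=C(CCC(C)(C)O)C(=O)C1
F8 | step 13 | racemic 1-(5,7-dihydroxy-2,2-dimethylchroman-6-yl)-3-[4-hydroxy-3-(3-methylbut-2-en-1-yl)phenyl]propan-1-ol | CC(C)=CCc1cc(CCC(O)c2c(O)cc3c(c2O)CCC(C)(C)O3)ccc1O
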